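The route rests on cutting the C5–C10 bond of the cyclohexane (ring C5–C10). C5 bears a carbonyl-level carbon (C4, the future acrolein) and the neighbouring quaternary C10 bears methyl plus a two-carbon arm (C1–C2, the future oxirane): the pattern left by an ester-enolate Claisen shift. One [3,3] rearrangement of a ten-membered (E)-allylic lactone therefore builds the carbocycle, the C5–C10 bond and both new stereocentres, leaving a C10 vinyl and a C5 carboxyl group. The precursor is that lactone with a free C6 hydroxyl (rearranged as its chelated dilithium enolate), the C8/C9 acetonide from D-erythronolactone and a silyloxyethyl arm on C7.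

Key step: step 18

Assumption: the target is taken with the configuration written in its SMILES; atoms are numbered as in elemanolides (ring C5–C10, oxirane C1–C2, acrolein C3/C4/C15, lactone C11–C13, methyl C14).
Remark: with a four-atom tether, only the chair array from the E-alkene and the enolate whose oxygen is cis to C6 can place C1 trans to C4; the C6 hydroxyl is therefore left free, so that chelation fixes this enolate geometry and β-elimination is excluded.

Step 1
Reactants: 1 2,3-O-isopropylidene-D-erythronolactone
Product: 2 hydroxy Weinreb amide (ring-opened lactone; cis-dioxolane centres C8 and C9 as in 1; free C7 hydroxyl)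
Conditions: MeNH(OMe)·HCl, i-PrMgCl, THF, −20 → 0 °C
Reagents that add atoms: N,O-dimethylhydroxylamine hydrochloride, CNOC.Cl
Why: Aminolysis of the γ-lactone by the magnesium amide of N,O-dimethylhydroxylamine (Weinreb amide formation) opens the ring without touching either stereocentre.

Step 2
Reactants: 2 hydroxy Weinreb amide
Product: 3 C7 tert-butyldimethylsilyl ether of the Weinreb amide
Conditions: TBSCl, imidazole, DMF, rt
Reagents that add atoms: tert-butyldimethylsilyl chloride, CC(C)(C)[Si](C)(C)Cl
Why: Silylation of the primary alcohol prevents relactonisation and masks C7–OH for the next four steps.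

Step 3
Reactants: 3 silylated Weinreb amide
Product: 4 methyl ketone (C10 carbonyl carrying the C14 methyl)
Conditions: MeMgBr, THF, 0 °C
Reagents that add atoms: methylmagnesium bromide, C[Mg]Br
Why: Grignard addition to a Weinreb amide stops at the chelated tetrahedral stage and should give the ketone without over-addition or epimerisation at C9.

Step 4
Reactants: 4 methyl ketone; 5 tert-butyl diethylphosphonoacetate
Product: 6 (E)-tert-butyl enoate (C10=C1 with C9 trans to C2; C7 silyl ether)
Conditions: NaH, THF, 0 °C → rt; minor Z isomer removed by chromatography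
Reagents that add atoms: none
Why: Horner–Wadsworth–Emmons olefination of a methyl ketone bearing a branched α-substituent should favour the E-trisubstituted enoate, which fixes the alkene geometry needed in step 18.

Step 5
Reactants: 6 (E)-enoate silyl ether
Product: 7 primary alcohol (C7–OH)
Conditions: HF·pyridine, pyridine, THF, 0 °C → rt
Reagents that add atoms: none
Why: Buffered fluoride desilylation avoids alkoxide formation and thus oxa-Michael closure onto the enoate.

Step 6
Reactants: 7 primary alcohol
Product: 8 C7 aldehyde (cis-dioxolane carbaldehyde used crude)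
Conditions: Dess–Martin periodinane, NaHCO3, CH2Cl2, rt
Reagents that add atoms: none
Why: Dess–Martin oxidation under buffered neutral conditions should give the α-alkoxy aldehyde without epimerisation at C8.

Step 7
Reactants: 8 aldehyde; 9 methyl bis(2,2,2-trifluoroethyl)phosphonoacetate
Product: 10 (Z)-methyl enoate (C7=C11 with C8 cis to C12; tert-butyl enoate unchanged)
Conditions: KN(SiMe3)2, 18-crown-6, THF, −78 °C
Reagents that add atoms: none
Why: Still–Gennari olefination gives the Z-enoate kinetically at −78 °C, where the α-stereocentre of the aldehyde should be safe.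

Step 8
Reactants: 10 (Z)-enoate; 11 nitromethane
Product: 12 γ-nitro ester (new C7 centre; nitromethyl carbon C6 syn to O8; CH2CO2Me is the C11–C12 arm)
Conditions: DBU (0.2 equiv), MeNO2 as solvent, 0 °C → rt
Reagents that add atoms: none
Why: Michael addition of the nitronate to the Z-γ-alkoxy enoate; 1,3-allylic strain holds C8–H in the alkene plane and the nucleophile enters C7 from the face of the dioxolane oxygen O8, away from the substituted C9, while the β,β-disubstituted tert-butyl enoate is inert.

Step 9
Reactants: 12 γ-nitro ester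
Product: 13 nitro alcohol (C12–OH)
Conditions: LiBH4, THF, MeOH (1 equiv), 0 °C → rt
Reagents that add atoms: none
Why: LiBH4 reduces the saturated methyl ester chemoselectively, leaving the conjugated tert-butyl ester and the nitro group.

Step 10
Reactants: 13 nitro alcohol
Product: 14 nitro compound with C12 tert-butyldimethylsilyl ether
Conditions: TBSCl, imidazole, CH2Cl2, rt
Reagents that add atoms: tert-butyldimethylsilyl chloride, CC(C)(C)[Si](C)(C)Cl
Why: Standard silylation protects the arm as an ether that later leaves together with the acetonide.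

Step 11
Reactants: 14 silylated nitro compound
Product: 16 C6 aldehyde, via sodium nitronate 15 (not isolated)
Conditions: NaOMe, MeOH, 0 °C; then TiCl3, NH4OAc, H2O (pH about 6), 0 °C → rt
Reagents that add atoms: sodium methoxide, C[O-].[Na+] (sodium in 15 only); water, O
Why: Reductive Nef reaction; the nitronate is reduced by TiCl3 to the imine, which hydrolyses in the buffered medium without loss of the acetonide or epimerisation at C7.

Step 12
Reactants: 16 aldehyde; 17 1-(tert-butyldimethylsilyloxy)-1-methoxyethene
Product: 18 β-hydroxy methyl ester (new C6 carbinol; O6 syn to the C7 arm and anti to O8)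
Conditions: BF3·OEt2, CH2Cl2, −78 °C
Reagents that add atoms: none
Why: Mukaiyama acetate aldol under non-chelating conditions; Felkin–Anh addition anti to C8 and the 1,3-anti preference of the β-alkoxy aldehyde reinforce each other in this 2,3-anti aldehyde and should set C6 as required.

Step 13
Reactants: 18 β-hydroxy ester
Product: 19 C6 triethylsilyl ether
Conditions: TESOTf, 2,6-lutidine, CH2Cl2, −78 °C
Reagents that add atoms: triethylsilyl triflate, CC[Si](CC)(CC)OS(=O)(=O)C(F)(F)F
Why: Temporary silylation blocks β-lactone formation during carboxyl activation in step 16.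

Step 14
Reactants: 19 silyl ether methyl ester
Product: 20 C4 carboxylic acid (tert-butyl enoate intact)
Conditions: LiOH, THF/MeOH/H2O, 0 °C → rt; aq. HCl to pH 4
Reagents that add atoms: lithium hydroxide, [Li+].[OH-]
Why: Saponification discriminates the unhindered methyl ester from the conjugated tert-butyl ester.

Step 15
Reactants: 20 acid enoate
Product: 21 seco acid (C2 allylic alcohol; E-alkene)
Conditions: i-Bu2AlH (5 equiv), CH2Cl2, −78 °C; aq. potassium sodium tartrate
Reagents that add atoms: none
Why: 1,2-Reduction of the enoate by i-Bu2AlH, during which the carboxyl group is protected as its aluminium carboxylate, which is not reduced at −78 °C.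

Step 16
Reactants: 21 seco acid
Product: 23 ten-membered lactone with C6 triethylsilyl ether, via mixed anhydride 22 (not isolated)
Conditions: 2-methyl-6-nitrobenzoic anhydride, DMAP, Et3N, toluene (2 mM, slow addition), rt → 40 °C
Reagents that add atoms: 2-methyl-6-nitrobenzoic anhydride, Cc1cccc([N+](=O)[O-])c1C(=O)OC(=O)c1c(C)cccc1[N+](=O)[O-] (acyl group in 22 only)
Why: Shiina macrolactonisation, a method suited to medium rings, closes the O–C4 bond onto the primary allylic alcohol under high dilution.

Step 17
Reactants: 23 silylated lactone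
Product: 24 ten-membered (E)-allylic β-hydroxy lactone (free C6–OH; C8/C9 acetonide; C7 silyloxyethyl arm)
Conditions: HF·pyridine, pyridine, THF, 0 °C
Reagents that add atoms: none
Why: The triethylsilyl ether is cleaved selectively by buffered fluoride in the presence of the tert-butyldimethylsilyl ether and the acetonide.

Step 18
Reactants: 24 β-hydroxy lactone
Product: 26 cyclohexanecarboxylic acid (C10 methyl and vinyl; C5 carboxyl cis to the methyl and to O6), via dilithium alkoxide enolate 25 (not isolated)
Conditions: LiN(i-Pr)2 (2.5 equiv), THF, −78 → 0 °C, then rt → 40 °C; aq. HCl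
Reagents that add atoms: lithium diisopropylamide, [Li+].CC(C)[N-]C(C)C (lithium in 25 only)
Why: Two equivalents of base give the lithium alkoxide/lithium enolate chelate 25, in which the enolate oxygen is held cis to C6 (C6 trans to the ring oxygen); this oxa-analogue of an E,E-cyclodeca-1,5-diene undergoes a [3,3]-sigmatropic ester-enolate Claisen shift that forms C5–C10 and breaks O–C2. The closest known reactions are the Ireland–Claisen ring contraction of macrocyclic allylic lactones and the dianionic enolate Claisen rearrangement of allyl β-hydroxy esters. The cyclohexane closes by transannular attack of the enolate carbon C5 on C10 (6-exo-trig with respect to C10=C1, enolexo with respect to C5=C4) through a chair array fused trans-decalin-like to the forming ring. C10 is set by the E geometry of C10=C1 in that chair (methyl axial, cis to C4); C5 is set by the chelate, which keeps O6 in the enolate plane so that C10 bonds to the face carrying C7 and C4 ends cis to O6. The step needs this chair to win over the alternative chair (O6 out of plane, both new centres inverted) and over the boat, and rearrangement to outrun fragmentation: the chelate favours the first, the E,E geometry secures the second, and the alkoxide, a non-leaving group, shuts off β-elimination.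

Step 19
Reactants: 26 β-hydroxy acid
Product: 28 C6 tert-butyldimethylsilyl ether acid, via bis-silyl derivative 27 (not isolated)
Conditions: TBSOTf (3 equiv), 2,6-lutidine, CH2Cl2, 0 °C; then K2CO3, MeOH/THF/H2O, rt
Reagents that add atoms: tert-butyldimethylsilyl triflate, CC(C)(C)[Si](C)(C)OS(=O)(=O)C(F)(F)F
Why: The silyl triflate silylates the hindered C6 alcohol and the acid, and mild methanolysis then cleaves only the silyl ester.

Step 20
Reactants: 28 silyloxy acid
Product: 29 methyl ketone (C4 carbonyl)
Conditions: MeLi (5 equiv), Et2O, 0 °C → rt; inverse quench into aq. NH4Cl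
Reagents that add atoms: methyllithium, [Li]C
Why: Addition of methyllithium to the lithium carboxylate gives a stable dilithium gem-diolate that releases the ketone only on work-up, so neither over-addition nor β-elimination of the silyloxy group should occur.

Step 21
Reactants: 29 methyl ketone
Product: 30 isopropenyl compound (C4=C15)
Conditions: Cp2TiMe2, toluene/THF, 70 °C
Reagents that add atoms: dimethyltitanocene, C[Ti](C)(C1C=CC=C1)C1C=CC=C1
Why: Petasis methylenation is non-basic and should convert the hindered β-silyloxy ketone without enolisation, epimerisation at C5 or elimination.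

Step 22
Reactants: 30 isopropenyl compound
Product: 31 triol (free O8–H, O9–H and C12–OH; C6 silyl ether kept)
Conditions: camphorsulfonic acid (0.2 equiv), MeOH, rt
Reagents that add atoms: none
Why: Acid-catalysed transketalisation removes the acetonide and the primary silyl ether, while the secondary silyl ether flanked by C5 and C7 is too hindered to cleave.

Step 23
Reactants: 31 triol
Product: 33 cis-fused γ-lactone onto O8 with free O9–H, via lactol 32 (not isolated)
Conditions: TEMPO (0.2 equiv), PhI(OAc)2, CH2Cl2, rt
Reagents that add atoms: none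
Why: Oxoammonium oxidation takes the primary alcohol to the aldehyde, which closes to the five-membered lactol with the cis O8–H and is oxidised on to the lactone; the hindered secondary O9–H is left.

Step 24
Reactants: 33 hydroxy lactone
Product: 36 α-methylene lactone (C11=C13), via Mannich base 34 (not isolated), via ammonium iodide 35 (not isolated)
Conditions: LiN(i-Pr)2 (2.3 equiv), THF, −78 °C; Me2N=CH2 iodide, −78 °C → rt; then MeI, MeOH; then NaHCO3, EtOAc/H2O
Reagents that add atoms: N,N-dimethylmethyleneiminium iodide, C=[N+](C)C.[I-]; methyl iodide, CI (methyl in 35 only)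
Why: Aminomethylation of the lactone enolate with Eschenmoser's salt (the O9 alkoxide is a spectator) and elimination of the quaternised amine is the standard α-methylenation of γ-lactones.

Step 25
Reactants: 36 α-methylene lactone
Product: 37 (1S)-oxirane (vinyl group epoxidised)
Conditions: VO(acac)2 (0.1 equiv), t-BuOOH, CH2Cl2, 0 °C → rt
Reagents that add atoms: tert-butyl hydroperoxide, CC(C)(C)OO
Why: Hydroxyl-directed vanadium epoxidation of the homoallylic alcohol; the vanadate on the cis O9 delivers oxygen to the face of the axial vinyl group turned toward C9, whose CH2 end must point away from the ring because the axial O8 fills the space under it, and the isopropenyl and acrylate alkenes are not directed.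

Step 26
Reactants: 37 epoxy alcohol; 38 methacrylic anhydride
Product: 39 C9 methacrylate
Conditions: DMAP, Et3N, CH2Cl2, rt
Reagents that add atoms: none
Why: DMAP-catalysed acylation esterifies the only free hydroxyl under conditions the oxirane tolerates.

Step 27
Reactants: 39 methacrylate
Product: 41 enal with C6 silyl ether, via allylic alcohol 40 (not isolated)
Conditions: SeO2 (0.5 equiv), t-BuOOH, CH2Cl2, rt; then Dess–Martin periodinane, NaHCO3, CH2Cl2
Reagents that add atoms: selenium dioxide, O=[Se]=O; tert-butyl hydroperoxide, CC(C)(C)OO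
Why: Selenium dioxide allylic oxidation (ene reaction then [2,3] shift) attacks the methyl group of the only electron-rich alkene bearing allylic hydrogens, and the periodinane takes residual allylic alcohol on to the enal.

Step 28
Reactants: 41 silyl-protected enal
Product: 42 CNP0124638.3
Conditions: HF·pyridine, pyridine, THF, 0 °C → rt
Reagents that add atoms: none
Why: Buffered fluoride desilylation frees the C6 hydroxyl last, under conditions that should spare the oxirane, enal, methacrylate and α-methylene lactone.

Compound list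
1 | 2,3-O-isopropylidene-D-erythronolactone, (3aR,6aR) | O=C1OC[C@H]2OC(C)(C)O[C@@H]12 | starting material
2 | hydroxy Weinreb amide | OC[C@H]1OC(C)(C)O[C@H]1C(=O)N(C)OC | intermediate
3 | silylated Weinreb amide | CC(C)(C)[Si](C)(C)OC[C@H]1OC(C)(C)O[C@H]1C(=O)N(C)OC | intermediate
4 | methyl ketone | CC(C)(C)[Si](C)(C)OC[C@H]1OC(C)(C)O[C@H]1C(C)=O | intermediate
5 | tert-butyl diethylphosphonoacetate | CCOP(=O)(CC(=O)OC(C)(C)C)OCC | starting material
6 | (E)-tert-butyl enoate, C7 silyl ether | CC(C)(C)[Si](C)(C)OC[C@H]1OC(C)(C)O[C@H]1/C(C)=C/C(=O)OC(C)(C)C | intermediate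
7 | primary alcohol | OC[C@H]1OC(C)(C)O[C@H]1/C(C)=C/C(=O)OC(C)(C)C | intermediate
8 | C7 aldehyde | O=C[C@H]1OC(C)(C)O[C@H]1/C(C)=C/C(=O)OC(C)(C)C | intermediate
9 | methyl bis(2,2,2-trifluoroethyl)phosphonoacetate | COC(=O)CP(=O)(OCC(F)(F)F)OCC(F)(F)F | starting material
10 | (Z)-methyl enoate | COC(=O)/C=C\[C@H]1OC(C)(C)O[C@H]1/C(C)=C/C(=O)OC(C)(C)C | intermediate
11 | nitromethane | C[N+](=O)[O-] | starting material
12 | γ-nitro ester | [O-][N+](=O)C[C@@H](CC(=O)OC)[C@H]1OC(C)(C)O[C@H]1/C(C)=C/C(=O)OC(C)(C)C | intermediate
13 | nitro alcohol | [O-][N+](=O)C[C@@H](CCO)[C@H]1OC(C)(C)O[C@H]1/C(C)=C/C(=O)OC(C)(C)C | intermediate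
14 | nitro silyl ether | [O-][N+](=O)C[C@@H](CCO[Si](C)(C)C(C)(C)C)[C@H]1OC(C)(C)O[C@H]1/C(C)=C/C(=O)OC(C)(C)C | intermediate
15 | sodium nitronate | [Na+].[O-][N+]([O-])=C[C@@H](CCO[Si](C)(C)C(C)(C)C)[C@H]1OC(C)(C)O[C@H]1/C(C)=C/C(=O)OC(C)(C)C | intermediate
16 | C6 aldehyde | O=C[C@@H](CCO[Si](C)(C)C(C)(C)C)[C@H]1OC(C)(C)O[C@H]1/C(C)=C/C(=O)OC(C)(C)C | intermediate
17 | 1-(tert-butyldimethylsilyloxy)-1-methoxyethene | C=C(OC)O[Si](C)(C)C(C)(C)C | starting material
18 | β-hydroxy methyl ester | COC(=O)C[C@H](O)[C@@H](CCO[Si](C)(C)C(C)(C)C)[C@H]1OC(C)(C)O[C@H]1/C(C)=C/C(=O)OC(C)(C)C | intermediate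
19 | C6 triethylsilyl ether | COC(=O)C[C@H](O[Si](CC)(CC)CC)[C@@H](CCO[Si](C)(C)C(C)(C)C)[C@H]1OC(C)(C)O[C@H]1/C(C)=C/C(=O)OC(C)(C)C | intermediate
20 | C4 acid | OC(=O)C[C@H](O[Si](CC)(CC)CC)[C@@H](CCO[Si](C)(C)C(C)(C)C)[C@H]1OC(C)(C)O[C@H]1/C(C)=C/C(=O)OC(C)(C)C | intermediate
21 | seco acid | OC(=O)C[C@H](O[Si](CC)(CC)CC)[C@@H](CCO[Si](C)(C)C(C)(C)C)[C@H]1OC(C)(C)O[C@H]1/C(C)=C/CO | intermediate
22 | mixed anhydride | Cc1cccc([N+](=O)[O-])c1C(=O)OC(=O)C[C@H](O[Si](CC)(CC)CC)[C@@H](CCO[Si](C)(C)C(C)(C)C)[C@H]1OC(C)(C)O[C@H]1/C(C)=C/CO | intermediate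
23 | ten-membered lactone, C6 triethylsilyl ether | O=C1C[C@H](O[Si](CC)(CC)CC)[C@@H](CCO[Si](C)(C)C(C)(C)C)[C@H]2OC(C)(C)O[C@H]2/C(C)=C/CO1 | intermediate
24 | ten-membered (E)-allylic β-hydroxy lactone (key-step precursor) | O=C1C[C@H](O)[C@@H](CCO[Si](C)(C)C(C)(C)C)[C@H]2OC(C)(C)O[C@H]2/C(C)=C/CO1 | intermediate
25 | dilithium alkoxide enolate | [Li+].[Li+].[O-]/C1=C\[C@H]([O-])[C@@H](CCO[Si](C)(C)C(C)(C)C)[C@H]2OC(C)(C)O[C@H]2/C(C)=C/CO1 | intermediate
26 | cyclohexanecarboxylic acid (key-step product) | CC1(C)O[C@@H]2[C@H](O1)[C@H](CCO[Si](C)(C)C(C)(C)C)[C@@H](O)[C@@H](C(=O)O)[C@]2(C)C=C | intermediate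
27 | bis-silyl derivative (silyl ester, silyl ether) | CC1(C)O[C@@H]2[C@H](O1)[C@H](CCO[Si](C)(C)C(C)(C)C)[C@@H](O[Si](C)(C)C(C)(C)C)[C@@H](C(=O)O[Si](C)(C)C(C)(C)C)[C@]2(C)C=C | intermediate
28 | C6 silyloxy acid | CC1(C)O[C@@H]2[C@H](O1)[C@H](CCO[Si](C)(C)C(C)(C)C)[C@@H](O[Si](C)(C)C(C)(C)C)[C@@H](C(=O)O)[C@]2(C)C=C | intermediate
29 | C4 methyl ketone | CC1(C)O[C@@H]2[C@H](O1)[C@H](CCO[Si](C)(C)C(C)(C)C)[C@@H](O[Si](C)(C)C(C)(C)C)[C@@H](C(C)=O)[C@]2(C)C=C | intermediate
30 | isopropenyl compound | CC1(C)O[C@@H]2[C@H](O1)[C@H](CCO[Si](C)(C)C(C)(C)C)[C@@H](O[Si](C)(C)C(C)(C)C)[C@@H](C(C)=C)[C@]2(C)C=C | intermediate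
31 | triol | O[C@@H]1[C@H](O)[C@H](CCO)[C@@H](O[Si](C)(C)C(C)(C)C)[C@@H](C(C)=C)[C@]1(C)C=C | intermediate
32 | lactol | O[C@@H]1[C@@H]2OC(O)C[C@@H]2[C@@H](O[Si](C)(C)C(C)(C)C)[C@@H](C(C)=C)[C@]1(C)C=C | intermediate
33 | hydroxy γ-lactone | O[C@@H]1[C@@H]2OC(=O)C[C@@H]2[C@@H](O[Si](C)(C)C(C)(C)C)[C@@H](C(C)=C)[C@]1(C)C=C | intermediate
34 | Mannich base | O[C@@H]1[C@@H]2OC(=O)C(CN(C)C)[C@@H]2[C@@H](O[Si](C)(C)C(C)(C)C)[C@@H](C(C)=C)[C@]1(C)C=C | intermediate
35 | ammonium iodide | [I-].O[C@@H]1[C@@H]2OC(=O)C(C[N+](C)(C)C)[C@@H]2[C@@H](O[Si](C)(C)C(C)(C)C)[C@@H](C(C)=C)[C@]1(C)C=C | intermediate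
36 | α-methylene lactone | O[C@@H]1[C@@H]2OC(=O)C(=C)[C@@H]2[C@@H](O[Si](C)(C)C(C)(C)C)[C@@H](C(C)=C)[C@]1(C)C=C | intermediate
37 | (1S)-oxirane | O[C@@H]1[C@@H]2OC(=O)C(=C)[C@@H]2[C@@H](O[Si](C)(C)C(C)(C)C)[C@@H](C(C)=C)[C@]1(C)[C@H]1CO1 | intermediate
38 | methacrylic anhydride | C=C(C)C(=O)OC(=O)C(C)=C | starting material
39 | C9 methacrylate | C=C(C)C(=O)O[C@@H]1[C@@H]2OC(=O)C(=C)[C@@H]2[C@@H](O[Si](C)(C)C(C)(C)C)[C@@H](C(C)=C)[C@]1(C)[C@H]1CO1 | intermediate
40 | allylic alcohol | C=C(C)C(=O)O[C@@H]1[C@@H]2OC(=O)C(=C)[C@@H]2[C@@H](O[Si](C)(C)C(C)(C)C)[C@@H](C(=C)CO)[C@]1(C)[C@H]1CO1 | intermediate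
41 | silyl-protected enal | C=C(C)C(=O)O[C@@H]1[C@@H]2OC(=O)C(=C)[C@@H]2[C@@H](O[Si](C)(C)C(C)(C)C)[C@@H](C(=C)C=O)[C@]1(C)[C@H]1CO1 | intermediate
42 | CNP0124638.3 | C=C(C)C(=O)O[C@@H]1[C@@H]2OC(=O)C(=C)[C@@H]2[C@@H](O)[C@@H](C(=C)C=O)[C@]1(C)[C@H]1CO1 | target

Total step count: 28. Longest linear sequence: 28 steps (from 1; the other starting materials are commercial reagents).

Steps most likely to fail

Step 18 (key step). The dilithium enolate may fragment (ketene loss or retro-aldol opening) before it rearranges. The shift may also run through the other chair, with O6 out of the enolate plane, which would invert both new centres.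

Step 16. The strain of the ten-membered E-lactone may let intermolecular acylation (diolide and oligomers) outrun ring closure. The fallback sets out from 21 and comes back at 23. The ring is closed from the other side by a Mitsunobu macrolactonisation (PPh3, diisopropyl azodicarboxylate, toluene, high dilution), in which the primary allylic alcohol is activated and the carboxylate attacks C2. This detour makes no new compound (F0).

Step 25. Oxygen transfer to the hindered vinyl group may be slow and may show poor facial selectivity at C1. The fallback sets out from 36 and comes back at 37. The epoxidation is run to completion regardless of selectivity, giving 37 mixed with its C1 epimer F1. The mixture is then submitted to Jacobsen hydrolytic kinetic resolution with (S,S)-(salen)Co(OAc) and water. The catalyst is expected to open the (1R)-oxirane F1 to the diol F2 and leave the (1S)-oxirane 37, which is separated by chromatography.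

Further compounds
F0 | step 16 | none | none
F1 | step 25 | (1R)-oxirane, C1 epimer of 37 | O[C@@H]1[C@@H]2OC(=O)C(=C)[C@@H]2[C@@H](O[Si](C)(C)C(C)(C)C)[C@@H](C(C)=C)[C@]1(C)[C@@H]1CO1
F2 | step 25 | (1R)-1,2-diol from F1 | O[C@@H]1[C@@H]2OC(=O)C(=C)[C@@H]2[C@@H](O[Si](C)(C)C(C)(C)C)[C@@H](C(C)=C)[C@]1(C)[C@@H](O)CO
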